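Ring C of the upper flavan unit is disconnected at C4–C4a and O1–C2. The key step uses two features: O1 and C4a are ortho neighbours on ring A, bridging the C2–C3–C4 chain, and the C3 oxygen and the ring D aryl at C4 are cis. A triaryl borate of 3-benzyloxyphenol opens a trans-epoxy ketone at C4 with retention and, in the same operation, the released phenol closes ring C on the C2 ketone as a lactol. The precursor is the (2R,3S)-epoxide of the chalcone made from an 8-bromo-6-formyl perbenzylated (+)-catechin (rings D, F, E) and 3',4'-bis(benzyloxy)acetophenone (ring B).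

Key step: step 8

Remarks on the chemistry
- Target as read: a (2R,3R,4S) all-cis 7,3',4'-trihydroxyflavan-3-ol bonded from C4 to C6 of (+)-catechin (2R,3S). The precursor and product structures of the key step agree with this reading and need no correction.
- Upper-unit flavan numbering is used throughout: the ketone carbon of 10 becomes C2, the oxirane carbons become C3 (next to C=O) and C4 (next to ring D).
- Precursor design: the C8 bromine directs formylation to C6 and blocks the last nucleophilic position of ring D during the cationic opening; it is removed in the last step. The lower 3-OH is benzylated so that no free hydroxyl competes for boron.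
- Borate 12 is assembled from three molecules of phenol 11 and one boron atom (3 ArOH + BH3 → B(OAr)3 + 3 H2).
- Compounds 10 and 15 are acid-labile and should be purified on Et3N-deactivated silica; the C2 anomers of 15 are not separated.

Step 1
Reactants: 1 (+)-catechin
Product: 2 5,7,3',4'-tetra-O-benzyl-(+)-catechin
Conditions: BnBr (4.4 equiv), K2CO3, DMF, 0 °C to rt
Reagents that add atoms: benzyl bromide, BrCc1ccccc1
Why: Williamson etherification under carbonate alkylates only the four acidic phenols and leaves the secondary 3-OH and both stereocentres untouched.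

Step 2
Reactants: 2 5,7,3',4'-tetra-O-benzyl-(+)-catechin
Product: 3 3,5,7,3',4'-penta-O-benzyl-(+)-catechin
Conditions: NaH, BnBr, Bu4NI (cat.), DMF, 0 °C to rt
Reagents that add atoms: benzyl bromide, BrCc1ccccc1
Why: Williamson ether synthesis through the sodium alkoxide of the only remaining hydroxyl; with every phenol capped, C2 cannot epimerise by ring opening.

Step 3
Reactants: 3 3,5,7,3',4'-penta-O-benzyl-(+)-catechin
Product: 4 8-bromo-3,5,7,3',4'-penta-O-benzyl-(+)-catechin
Conditions: NBS (1.05 equiv), CH2Cl2, −40 °C to rt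
Reagents that add atoms: N-bromosuccinimide, O=C1CCC(=O)N1Br
Why: Electrophilic aromatic bromination of the phloroglucinol-type ring D, for which C8 is the established preferred position in O-benzylated catechins, while ring E is far less activated.

Step 4
Reactants: 4 8-bromo-3,5,7,3',4'-penta-O-benzyl-(+)-catechin
Product: 6 8-bromo-6-formyl-3,5,7,3',4'-penta-O-benzyl-(+)-catechin, via iminium salt 5 (not isolated)
Conditions: POCl3, DMF, 0 to 70 °C; then H2O, rt
Reagents that add atoms: N,N-dimethylformamide, CN(C)C=O; water, O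
Why: Vilsmeier–Haack formylation: with C8 brominated, C6 is the only free position of the still trioxygen-activated ring D, so the chloroiminium electrophile can only enter there, and hydrolysis of iminium salt 5 gives the aldehyde.

Step 5
Reactants: 6 8-bromo-6-formyl-3,5,7,3',4'-penta-O-benzyl-(+)-catechin; 7 3',4'-bis(benzyloxy)acetophenone
Product: 9 (E)-1-[3,4-bis(benzyloxy)phenyl]-3-(8-bromo-3,5,7,3',4'-penta-O-benzylcatechin-6-yl)prop-2-en-1-one, via aldol adduct 8 (not isolated)
Conditions: KOH, EtOH–THF, rt to 50 °C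
Reagents that add atoms: none
Why: Claisen–Schmidt condensation: the acetophenone enolate adds to the non-enolisable aldehyde and E1cB dehydration of aldol 8 gives the conjugated E-enone as the thermodynamic isomer.

Step 6
Reactants: 9 (E)-chalcone
Product: 10 [3,4-bis(benzyloxy)phenyl] (2R,3S)-3-(8-bromo-3,5,7,3',4'-penta-O-benzylcatechin-6-yl)oxiran-2-yl ketone (trans-epoxy ketone)
Conditions: poly-L-leucine (immobilised), urea–H2O2, DBU, THF, rt
Reagents that add atoms: urea–hydrogen peroxide, NC(N)=O.OO
Why: Juliá–Colonna epoxidation (a Weitz–Scheffer-type nucleophilic epoxidation): hydroperoxide adds to the enone β-carbon inside the helical poly-L-leucine, which on E-chalcones delivers oxygen to the face that gives the (2R,3S) oxirane, the E geometry becoming trans and the remote catechin stereocentres not expected to override catalyst control.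

Step 7
Reactants: 11 3-(benzyloxy)phenol (3 equiv, three molecules per boron)
Product: 12 tris(3-benzyloxyphenyl) borate
Conditions: BH3·SMe2 (1.0 equiv for 3.0 equiv of 11), toluene, 0 °C to 80 °C; evaporate, redissolve in CH2Cl2, use directly
Reagents that add atoms: borane–dimethyl sulfide, C[S+](C)[BH3-]; 3-(benzyloxy)phenol (second molecule of 11), Oc1cccc(OCc2ccccc2)c1; 3-(benzyloxy)phenol (third molecule of 11), Oc1cccc(OCc2ccccc2)c1
Why: Borate ester formation by stepwise protonolysis of the three B–H bonds of borane, one by each of three molecules of phenol 11, with heating to complete the slower third substitution; the only by-products, H2 and Me2S, are volatile, so the triaryl borate is obtained free of water and acid.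

Step 8
Reactants: 10 trans-epoxy ketone; 12 tris(3-benzyloxyphenyl) borate
Product: 15 (3R,4S)-7-(benzyloxy)-2-[3,4-bis(benzyloxy)phenyl]-4-(8-bromo-3,5,7,3',4'-penta-O-benzylcatechin-6-yl)chromane-2,3-diol (3,4-cis lactol), via cyclic borate ester 13 (not isolated), via keto-phenol 14 (not isolated)
Conditions: 12 (1.5 equiv), CH2Cl2, −78 to −20 °C; then aq NaHCO3
Reagents that add atoms: none
Why: Proposed new method: boron of 12 binds the oxirane oxygen, C4–O ionises to a contact ion pair whose cation is stabilised by the trioxygenated ring D, and an aryloxy ligand on the same boron hands its ortho carbon (para to the benzyloxy group) to C4 on the face the oxygen has just left; proton loss gives borate 13 and aqueous work-up releases keto-phenol 14. The closest known reaction type is the syn-selective ortho C-alkylation of phenols by aryl oxiranes through triaryl borates, applied here to an α,β-epoxy ketone. Ring C closes by 6-exo-trig addition of the liberated ring A phenol to the C2 ketone (hemiketalisation). The one new stereocentre, C4, is controlled by the oxirane configuration fixed in step 6 and by the boron-tethered front-side delivery (retention), which turns the trans-oxirane into the 3,4-cis (3R,4S) array while C3 keeps its C–O bond. Required are opening at C4 and not C3, syn and not anti attack, and alkylation at the ring A carbon para to the benzyloxy group: donor ring D against the carbonyl-deactivated C3 secures the site, intramolecular transfer in CH2Cl2 at low temperature secures the face, and sterics together with para activation secure the ring A position. The C8 bromide keeps ring D from alkylating itself, and the weak Lewis acidity of the borate should hold back acyl migration.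

Step 9
Reactants: 15 3,4-cis lactol
Product: 16 (2R,3R,4S)-7-(benzyloxy)-2-[3,4-bis(benzyloxy)phenyl]-4-(8-bromo-3,5,7,3',4'-penta-O-benzylcatechin-6-yl)chroman-3-ol (all-cis)
Conditions: Et3SiH, BF3·OEt2, CH2Cl2, −78 to −40 °C
Reagents that add atoms: none
Why: Ionic hydrogenation of a cyclic hemiketal: BF3 ionises the lactol to the aryl-stabilised C2 oxocarbenium ion and Et3SiH delivers hydride to the face opposite the cis C3 oxygen and C4 aryl group, which places ring B cis to both and sets C2 as R.

Step 10
Reactants: 16 all-cis protected bromo-biflavan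
Product: 17 CNP0141631.2
Conditions: H2 (1 atm), Pd(OH)2/C, Et3N (1.2 equiv), THF–MeOH, rt
Reagents that add atoms: none
Why: Catalytic hydrogenolysis cleaves the eight benzyl ethers and the C8–Br bond (hydrodehalogenation) without touching any stereocentre, while Et3N traps HBr so that the acid-labile C4–C6 interflavan bond survives.

Compound list
1 | (+)-catechin, (2R,3S)-2-(3,4-dihydroxyphenyl)chromane-3,5,7-triol | O[C@H]1Cc2c(O)cc(O)cc2O[C@@H]1c1ccc(O)c(O)c1 | starting material
2 | 5,7,3',4'-tetra-O-benzyl-(+)-catechin (3-OH free) | c1c(OCc3ccccc3)cc2c(c1OCc3ccccc3)C[C@H](O)[C@@H](c1ccc(OCc3ccccc3)c(OCc3ccccc3)c1)O2 | intermediate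
3 | 3,5,7,3',4'-penta-O-benzyl-(+)-catechin | c1c(OCc3ccccc3)cc2c(c1OCc3ccccc3)C[C@H](OCc3ccccc3)[C@@H](c1ccc(OCc3ccccc3)c(OCc3ccccc3)c1)O2 | intermediate
4 | 8-bromo-3,5,7,3',4'-penta-O-benzyl-(+)-catechin | c1c(OCc3ccccc3)c(Br)c2c(c1OCc3ccccc3)C[C@H](OCc3ccccc3)[C@@H](c1ccc(OCc3ccccc3)c(OCc3ccccc3)c1)O2 | intermediate
5 | C6 N,N-dimethyliminium dichlorophosphate of 4 (ArCH=NMe2+), formed in the flask | C[N+](C)=Cc1c(OCc3ccccc3)c(Br)c2c(c1OCc3ccccc3)C[C@H](OCc3ccccc3)[C@@H](c1ccc(OCc3ccccc3)c(OCc3ccccc3)c1)O2.[O-]P(=O)(Cl)Cl | intermediate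
6 | 8-bromo-6-formyl-3,5,7,3',4'-penta-O-benzyl-(+)-catechin | O=Cc1c(OCc3ccccc3)c(Br)c2c(c1OCc3ccccc3)C[C@H](OCc3ccccc3)[C@@H](c1ccc(OCc3ccccc3)c(OCc3ccccc3)c1)O2 | intermediate
7 | 3',4'-bis(benzyloxy)acetophenone | CC(=O)c1ccc(OCc2ccccc2)c(OCc2ccccc2)c1 | starting material
8 | aldol adduct, 1-[3,4-bis(benzyloxy)phenyl]-3-hydroxy-3-(8-bromo-penta-O-benzylcatechin-6-yl)propan-1-one (carbinol epimers), formed in the flask | O=C(c1ccc(OCc3ccccc3)c(OCc3ccccc3)c1)CC(O)c1c(OCc3ccccc3)c(Br)c2c(c1OCc3ccccc3)C[C@H](OCc3ccccc3)[C@@H](c1ccc(OCc3ccccc3)c(OCc3ccccc3)c1)O2 | intermediate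
9 | (E)-chalcone, (E)-1-[3,4-bis(benzyloxy)phenyl]-3-(8-bromo-penta-O-benzylcatechin-6-yl)prop-2-en-1-one | O=C(c1ccc(OCc3ccccc3)c(OCc3ccccc3)c1)/C=C/c1c(OCc3ccccc3)c(Br)c2c(c1OCc3ccccc3)C[C@H](OCc3ccccc3)[C@@H](c1ccc(OCc3ccccc3)c(OCc3ccccc3)c1)O2 | intermediate
10 | trans-epoxy ketone, [3,4-bis(benzyloxy)phenyl] (2R,3S)-3-(8-bromo-penta-O-benzylcatechin-6-yl)oxiran-2-yl ketone | O=C(c1ccc(OCc3ccccc3)c(OCc3ccccc3)c1)[C@@H]4O[C@H]4c1c(OCc3ccccc3)c(Br)c2c(c1OCc3ccccc3)C[C@H](OCc3ccccc3)[C@@H](c1ccc(OCc3ccccc3)c(OCc3ccccc3)c1)O2 | intermediate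
11 | 3-(benzyloxy)phenol | Oc1cccc(OCc2ccccc2)c1 | starting material
12 | tris(3-benzyloxyphenyl) borate | B(Oc1cccc(OCc2ccccc2)c1)(Oc1cccc(OCc2ccccc2)c1)Oc1cccc(OCc2ccccc2)c1 | intermediate
13 | cyclic borate ester of the ring-opened product (boron bridges O3 and the ring A oxygen in a seven-membered ring and keeps one 3-benzyloxyphenoxy ligand), formed in the flask | O=C(c1ccc(OCc3ccccc3)c(OCc3ccccc3)c1)[C@@H]1OB(Oc3cccc(OCc4ccccc4)c3)Oc3cc(OCc4ccccc4)ccc3[C@H]1c1c(OCc3ccccc3)c(Br)c2c(c1OCc3ccccc3)C[C@H](OCc3ccccc3)[C@@H](c1ccc(OCc3ccccc3)c(OCc3ccccc3)c1)O2 | intermediate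
14 | keto-phenol (open form of 15), (2R,3S)-1-[3,4-bis(benzyloxy)phenyl]-2-hydroxy-3-[4-(benzyloxy)-2-hydroxyphenyl]-3-(8-bromo-penta-O-benzylcatechin-6-yl)propan-1-one, formed in the flask | O=C(c1ccc(OCc3ccccc3)c(OCc3ccccc3)c1)[C@H](O)[C@@H](c1ccc(OCc3ccccc3)cc1O)c1c(OCc3ccccc3)c(Br)c2c(c1OCc3ccccc3)C[C@H](OCc3ccccc3)[C@@H](c1ccc(OCc3ccccc3)c(OCc3ccccc3)c1)O2 | intermediate
15 | 3,4-cis lactol, (3R,4S)-7-(benzyloxy)-2-[3,4-bis(benzyloxy)phenyl]-4-(8-bromo-penta-O-benzylcatechin-6-yl)chromane-2,3-diol (C2 anomers) | c3ccccc3COc1ccc2c(c1)OC(O)(c1ccc(OCc3ccccc3)c(OCc3ccccc3)c1)[C@H](O)[C@@H]2c1c(OCc3ccccc3)c(Br)c2c(c1OCc3ccccc3)C[C@H](OCc3ccccc3)[C@@H](c1ccc(OCc3ccccc3)c(OCc3ccccc3)c1)O2 | intermediate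
16 | all-cis protected bromo-biflavan, (2R,3R,4S)-7-(benzyloxy)-2-[3,4-bis(benzyloxy)phenyl]-4-(8-bromo-penta-O-benzylcatechin-6-yl)chroman-3-ol | c3ccccc3COc1ccc2c(c1)O[C@H](c1ccc(OCc3ccccc3)c(OCc3ccccc3)c1)[C@H](O)[C@@H]2c1c(OCc3ccccc3)c(Br)c2c(c1OCc3ccccc3)C[C@H](OCc3ccccc3)[C@@H](c1ccc(OCc3ccccc3)c(OCc3ccccc3)c1)O2 | intermediate
17 | CNP0141631.2, (2R,3R,4S)-2-(3,4-dihydroxyphenyl)-3,7-dihydroxychroman-4-yl unit bonded from C4 to C6 of (+)-catechin | Oc1ccc2c(c1)O[C@H](c1ccc(O)c(O)c1)[C@H](O)[C@@H]2c1c(O)cc2c(c1O)C[C@H](O)[C@@H](c1ccc(O)c(O)c1)O2 | target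

Total step count: 10.
Longest linear sequence: 9 steps (steps 1 to 6 and 8 to 10; step 7 is a one-step branch).

Steps most likely to fail

Step 8 (the step that goes beyond known chemistry). The ion pair may live long enough for the acyl group to shift to C4, or for the cation to leave the boron cage. Aryl transfer would then lose its facial control or occur para to the phenol oxygen. The fallback uses known chemistry: the carbonyl is masked as a protected carbinol, so the substrate is an ordinary aryl oxirane, the class on which borate syn-opening is established. It sets out from 10. NaBH4 in MeOH–THF at 0 °C should give the epoxy alcohol F1 (carbinol epimers, immaterial). TBSCl and imidazole in DMF should give the silyl ether F2. Borate 12 in CH2Cl2 at −78 °C, then aq NaHCO3, should open F2 at C4 with retention to the syn-opened phenol F3. Bu4NF in THF should give the triol F4. MnO2 in CH2Cl2 at rt should oxidise only the benzylic C2 carbinol; the keto-phenol 14 so formed closes to lactol 15, where the route is rejoined.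

Step 6. Hydroperoxide addition may be slow because the enone β-carbon is deactivated by the trioxygenated, doubly ortho-substituted ring D, and facial control inside the polypeptide may be incomplete. The fallback is an asymmetric Darzens condensation, which builds the C3–C4 bond and the oxirane from the aldehyde instead of oxidising the olefin. It sets out from 7 and 6. Treating 7 with LiHMDS and TMSCl in THF at −78 °C should give the trimethylsilyl enol ether F5, and NCS in THF at 0 °C should then give the α-chloro ketone F6. Condensing F6 with aldehyde 6 under a cinchona-derived quaternary ammonium phase-transfer catalyst (the pseudoenantiomer leading to the 2R,3S oxirane), LiOH·H2O, Bu2O, 0 °C, should give 10 directly; chalcone 9 is bypassed.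

Step 9. Hydride delivery to the nearly planar oxocarbenium ion may show too little facial bias and give the C2 epimer, or BF3 may open ring F. The fallback fixes C2 in the open chain and closes ring C by displacement. It sets out from 15, which reacts through its open form 14. Zn(BH4)2 in Et2O–THF at −20 °C should reduce the α-hydroxy ketone under chelation control to the anti-diol F7. Mitsunobu cyclisation (PPh3, DIAD, THF, 0 °C) should then let the ring A phenol displace the activated benzylic C2 hydroxyl with inversion, giving 16.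

Further compounds
F1 | step 8 | epoxy alcohol, NaBH4 reduction product of 10 with the trans-oxirane unchanged: [3,4-bis(benzyloxy)phenyl][3-(8-bromo-penta-O-benzylcatechin-6-yl)oxiran-2-yl]methanol (carbinol epimers) | OC(c1ccc(OCc3ccccc3)c(OCc3ccccc3)c1)[C@@H]4O[C@H]4c1c(OCc3ccccc3)c(Br)c2c(c1OCc3ccccc3)C[C@H](OCc3ccccc3)[C@@H](c1ccc(OCc3ccccc3)c(OCc3ccccc3)c1)O2
F2 | step 8 | tert-butyldimethylsilyl ether of F1 | CC(C)(C)[Si](C)(C)OC(c1ccc(OCc3ccccc3)c(OCc3ccccc3)c1)[C@@H]4O[C@H]4c1c(OCc3ccccc3)c(Br)c2c(c1OCc3ccccc3)C[C@H](OCc3ccccc3)[C@@H](c1ccc(OCc3ccccc3)c(OCc3ccccc3)c1)O2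
F3 | step 8 | syn-opened phenol, C2 silyl ether with free C3 hydroxyl and free ring A phenol (C3 R, C4 S in flavan numbering) | CC(C)(C)[Si](C)(C)OC(c1ccc(OCc3ccccc3)c(OCc3ccccc3)c1)[C@H](O)[C@@H](c1ccc(OCc3ccccc3)cc1O)c1c(OCc3ccccc3)c(Br)c2c(c1OCc3ccccc3)C[C@H](OCc3ccccc3)[C@@H](c1ccc(OCc3ccccc3)c(OCc3ccccc3)c1)O2
F4 | step 8 | triol, desilylated F3 (C2 carbinol epimers) | OC(c1ccc(OCc3ccccc3)c(OCc3ccccc3)c1)[C@H](O)[C@@H](c1ccc(OCc3ccccc3)cc1O)c1c(OCc3ccccc3)c(Br)c2c(c1OCc3ccccc3)C[C@H](OCc3ccccc3)[C@@H](c1ccc(OCc3ccccc3)c(OCc3ccccc3)c1)O2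
F5 | step 6 | trimethylsilyl enol ether of 7, {1-[3,4-bis(benzyloxy)phenyl]ethenyloxy}trimethylsilane | C=C(O[Si](C)(C)C)c1ccc(OCc2ccccc2)c(OCc2ccccc2)c1
F6 | step 6 | 2-chloro-1-[3,4-bis(benzyloxy)phenyl]ethanone | ClCC(=O)c1ccc(OCc2ccccc2)c(OCc2ccccc2)c1
F7 | step 9 | anti-diol, triol from chelation-controlled reduction of 14 (C2 and C3 hydroxyls anti, C2 defined) | O[C@@H](c1ccc(OCc3ccccc3)c(OCc3ccccc3)c1)[C@H](O)[C@@H](c1ccc(OCc3ccccc3)cc1O)c1c(OCc3ccccc3)c(Br)c2c(c1OCc3ccccc3)C[C@H](OCc3ccccc3)[C@@H](c1ccc(OCc3ccccc3)c(OCc3ccccc3)c1)O2
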